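**Plan**

- Retrosynthetic cuts (primed locants = caryophyllane numbering, unprimed = labdane numbering): C12–C4′ and C15–C5′ first, since the cyclohexene ring is the Diels–Alder adduct of the C12=C13–C14=C15 diene of trans-communic acid and a ring-trans C4′=C5′ enal. Then C8′=CH2 (Wittig), C4′–C8′ (Grob fragmentation of a 4/6/5 tricycle), C5′–C6′ (Dieckmann), C7′–C8′ (acetylide addition), C4′–C12′ (formaldehyde aldol), C4′–C5′ (carbonate acylation), and last C1′–C11′ and C9′–C10′.
- Enabling feature: the gem-dimethylcyclobutane C1′–C9′–C10′–C11′ is fused to the nine-membered ring so that C9′ (bonded to CH2-10′) is α and C1′ (bonded to CMe2-11′) is β to C8′, whose exocyclic methylene is a masked ketone. This is the head-to-tail [2+2] pattern of cyclohex-2-enone and isobutene.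
- Forward order of rings: cyclobutane on the six-membered ring (step 1), cyclopentanone annulated across C4′–C8′ (steps 2–7), the shared 6/5 bond cleaved to give the nine-membered ring (step 10), cyclohexene ring closed by cycloaddition (step 14), oxidation to the diacid (step 15).
- Stereochemistry: C1′ from the chiral Lewis acid; C9′ by base equilibration (cis at the 4/6 stage, trans at the 4/9 stage). The trans ring olefin comes from anti-periplanar fragmentation of a rigid trans-hydrindane, whose centres are set by convex-face additions and a hydroxyl-directed reduction. C4′, C5′ and C12 come from a formyl-endo cycloaddition on the exposed olefin face.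
- C4, C5, C9 and C10 are bought with trans-communic acid, which also converts any minor enantiomer of the sesquiterpene half into a separable diastereomer.

Key step: step 1

Remark: trans-communic acid (23) is taken as a purchasable diterpene acid (it is sold as an isolated natural product). The prolinol antipode of the catalyst in step 1 is the one that correlates with the (6R) adduct.

**Route**

Step 1
Reactants: 1 cyclohex-2-en-1-one; 2 isobutene
Product: 4 (1R,6R)-7,7-dimethylbicyclo[4.2.0]octan-2-one (cis-fused), via trans-fused photoadduct 3 (not isolated)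
Conditions: B-aryl oxazaborolidine (from an α,α-diarylprolinol and an arylboronic acid) activated with AlBr3 (50 mol %), 2 (excess, condensed), CH2Cl2, −75 °C, hν (366 nm); then basic Al2O3, CH2Cl2, 23 °C
Reagents that add atoms: none
Why: Coordination of the AlBr3-activated oxazaborolidine to the carbonyl oxygen of 1 shifts the enone absorption to longer wavelength, so that at 366 nm essentially only the bound enone is excited and reacts from its triplet state; the closest known reaction type is the chiral Lewis acid-catalysed intermolecular [2+2] photocycloaddition of cyclic enones with simple olefins. The triplet bonds first from C9′ (α-carbon) to the CH2 terminus of 2, and the resulting 1,4-diradical (tertiary C11′ radical and C1′ radical) closes the cyclobutane after spin inversion by C1′–C11′ radical recombination, a stepwise four-membered ring closure that these partners cannot undergo thermally. C1′ is fixed by the catalyst, whose aryl group shields one face of the enone β-carbon, and should have the R configuration required in 25. C9′ is not controlled in the photochemical event (trans-fused 3 is expected alongside), but it is α to the ketone and should converge on basic Al2O3 to the more stable cis fusion of 4; it is provisional and is reset in step 10. The step needs head-to-tail regiochemistry and enantioface selection: the first follows from bonding at the unhindered CH2 terminus with retention of the tertiary radical, the second from the catalyst, and the choice of wavelength suppresses the racemic background reaction of free 1.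

Step 2
Reactants: 4 (1R,6R)-7,7-dimethylbicyclo[4.2.0]octan-2-one; 5 dimethyl carbonate
Product: 6 methyl (1R,6R)-7,7-dimethyl-2-oxobicyclo[4.2.0]octane-3-carboxylate (keto–enol mixture at C4′)
Conditions: NaH (2.2 equiv), 5 (excess), THF, reflux; then 1 M HCl, 0 °C
Reagents that add atoms: none
Why: Claisen-type C-acylation of the sodium enolate, which can form only toward C4′ because enolisation toward C9′ would place a double bond exocyclic to the cyclobutane, and which is driven by formation of the stabilised β-keto ester enolate while the cis 4/6 fusion persists as the stable arrangement.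

Step 3
Reactants: 6 methyl (1R,6R)-7,7-dimethyl-2-oxobicyclo[4.2.0]octane-3-carboxylate
Product: 7 methyl (1R,3R,6R)-3-(hydroxymethyl)-7,7-dimethyl-2-oxobicyclo[4.2.0]octane-3-carboxylate (CH2OH anti to the cyclobutane)
Conditions: aq. CH2O (37%), KHCO3 (cat.), THF, 23 °C
Reagents that add atoms: formaldehyde, C=O
Why: Base-catalysed aldol addition (hydroxymethylation) of the β-keto ester to formaldehyde, in which the quaternary centre C4′ is set by axial attack on the enolate face opposite the cyclobutane, so that C12′ lies anti and the ester syn to the four-membered ring.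

Step 4
Reactants: 7 methyl (1R,3R,6R)-3-(hydroxymethyl)-7,7-dimethyl-2-oxobicyclo[4.2.0]octane-3-carboxylate
Product: 8 methyl (1R,3R,6R)-3-(tert-butyldiphenylsilyloxymethyl)-7,7-dimethyl-2-oxobicyclo[4.2.0]octane-3-carboxylate
Conditions: TBDPSCl, imidazole, DMAP (cat.), DMF, 23 °C
Reagents that add atoms: tert-butyl(chloro)diphenylsilane, CC(C)(C)[Si](Cl)(c1ccccc1)c1ccccc1
Why: Silylation of the primary alcohol blocks retro-aldol loss of formaldehyde and gives an ether that should withstand the hydrogenation, amide base, hydroxide, alkoxide and ylide used before its removal in step 12.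

Step 5
Reactants: 8 methyl (1R,3R,6R)-3-(tert-butyldiphenylsilyloxymethyl)-7,7-dimethyl-2-oxobicyclo[4.2.0]octane-3-carboxylate; 9 methyl propiolate
Product: 10 methyl (1R,2S,3R,6R)-3-(tert-butyldiphenylsilyloxymethyl)-2-hydroxy-2-(3-methoxy-3-oxoprop-1-ynyl)-7,7-dimethylbicyclo[4.2.0]octane-3-carboxylate
Conditions: 9, LiN(SiMe3)2, THF, −78 °C; then 8, −78 °C; AcOH quench at −78 °C
Reagents that add atoms: none
Why: 1,2-Addition of a lithium acetylide, a slim linear nucleophile that tolerates the quaternary and tertiary α-carbons of the ketone, from the convex face opposite C10′ and the axial ester, which sets C8′ with the hydroxyl syn to the cyclobutane and the new C7′ chain anti to it and trans to the C4′ ester.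

Step 6
Reactants: 10 methyl (1R,2S,3R,6R)-3-(tert-butyldiphenylsilyloxymethyl)-2-hydroxy-2-(3-methoxy-3-oxoprop-1-ynyl)-7,7-dimethylbicyclo[4.2.0]octane-3-carboxylate
Product: 12 spiro-γ-lactone (C8′ spiro carbon; lactone oxygen syn to the cyclobutane; C7′H2–C6′H2–C(=O) arm anti; C4′ ester and silyloxymethyl unchanged), via saturated hydroxy diester 11 (not isolated)
Conditions: H2 (1 atm), Pd/C, EtOAc, 23 °C; filter; then PPTS (cat.), toluene, 60 °C
Reagents that add atoms: none
Why: Heterogeneous hydrogenation saturates the alkyne without touching esters or the silyl ether, and the resulting γ-hydroxy ester closes to the five-membered lactone by acid-catalysed transesterification, with no stereocentre affected.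

Step 7
Reactants: 12 spiro-γ-lactone
Product: 15 trans-fused 4/6/5 tricyclic ketol (cyclopentanone C4′–C5′(=O)–C6′–C7′–C8′; C8′–OH syn to the cyclobutane; C4′–CH2OTBDPS on the opposite face), via hydroxy β-keto ester 13 (not isolated), via β-keto acid 14 (not isolated)
Conditions: NaN(SiMe3)2 (1.1 equiv), THF, −78 → 0 °C; then 1 M aq. NaOH, MeOH, 23 °C; then 1 M HCl to pH 3, 40 °C
Reagents that add atoms: none
Why: Dieckmann condensation of the lactone enolate (C6′) onto the C4′ ester followed by methoxide opening of the bridged keto lactone gives the β-keto ester enolate 13, which is saponified and decarboxylated on acidification; the trans ring fusion is dictated by the anti relationship of the C7′ chain and the ester fixed in steps 3 and 5, and the medium is never basic while a free ketone sits next to the C8′ alkoxide, so retro-aldol scrambling should be avoided.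

Step 8
Reactants: 15 trans-fused tricyclic ketol
Product: 16 trans-fused tricyclic diol (C5′–OH pseudo-equatorial; cis to the C12′ arm; trans to C8′–OH)
Conditions: Me4NBH(OAc)3, MeCN/AcOH (1:1), −20 °C
Reagents that add atoms: none
Why: Hydroxyl-directed reduction in which the triacetoxyborohydride exchanges onto the C8′ hydroxyl and delivers hydride intramolecularly to the C5′ ketone from that face, which is also the face away from the axial C12′ arm, so that C5′ is set with its hydroxyl trans to C8′–OH and cis to C12′.

Step 9
Reactants: 16 trans-fused tricyclic diol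
Product: 17 C5′ methanesulfonate of 16 (tertiary C8′–OH free)
Conditions: MsCl, Et3N, CH2Cl2, 0 °C
Reagents that add atoms: methanesulfonyl chloride, CS(=O)(=O)Cl
Why: Sulfonylation through the sulfene reaches the hindered secondary alcohol while the tertiary alcohol is inert, and the configuration at C5′ is retained because only the O–H bond reacts.

Step 10
Reactants: 17 C5′ methanesulfonate
Product: 19 (1R,4Z,9S)-4-(tert-butyldiphenylsilyloxymethyl)-11,11-dimethylbicyclo[7.2.0]undec-4-en-8-one (ring-trans olefin with C3′ and C6′ on opposite sides; the Z label arises only because C12′ bears oxygen; trans 4/9 fusion), via cis-fused cyclononenone 18 (not isolated)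
Conditions: KOt-Bu (3 equiv), t-BuOH/THF, 0 → 23 °C
Reagents that add atoms: none
Why: Grob fragmentation in which the C8′ alkoxide expels the mesylate across the anti-periplanar C4′–C8′ bond, and because C5′–O and C4′–C3′ are both pseudo-equatorial on the rigid trans-fused cyclopentane, C3′ and C6′ emerge anti across the new C4′=C5′ bond (trans ring olefin), after which the excess alkoxide equilibrates C9′ through the enolate to the more stable trans 4/9 fusion (9S).

Step 11
Reactants: 19 (1R,4Z,9S)-4-(tert-butyldiphenylsilyloxymethyl)-11,11-dimethylbicyclo[7.2.0]undec-4-en-8-one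
Product: 20 (1R,4Z,9S)-4-(tert-butyldiphenylsilyloxymethyl)-11,11-dimethyl-8-methylidenebicyclo[7.2.0]undec-4-ene
Conditions: Ph3PCH3Br, KOt-Bu, THF, 0 → 40 °C
Reagents that add atoms: methyltriphenylphosphonium bromide, C[P+](c1ccccc1)(c1ccccc1)c1ccccc1.[Br-]
Why: Wittig methylenation with the small unstabilised ylide converts the hindered C8′ ketone into the exocyclic methylene, and C9′ cannot be lost because it already holds its thermodynamic configuration.

Step 12
Reactants: 20 (1R,4Z,9S)-4-(tert-butyldiphenylsilyloxymethyl)-11,11-dimethyl-8-methylidenebicyclo[7.2.0]undec-4-ene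
Product: 21 [(1R,4Z,9S)-11,11-dimethyl-8-methylidenebicyclo[7.2.0]undec-4-en-4-yl]methanol
Conditions: Bu4NF, THF, 23 °C; aqueous work-up
Reagents that add atoms: none
Why: Fluoride-induced desilylation frees the primary allylic alcohol under non-acidic conditions that leave the strained olefin, the exocyclic methylene and the cyclobutane untouched.

Step 13
Reactants: 21 [(1R,4Z,9S)-11,11-dimethyl-8-methylidenebicyclo[7.2.0]undec-4-en-4-yl]methanol
Product: 22 (1R,4Z,9S)-11,11-dimethyl-8-methylidenebicyclo[7.2.0]undec-4-ene-4-carbaldehyde (ring-trans enal)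
Conditions: MnO2 (activated, excess), CH2Cl2, 23 °C
Reagents that add atoms: none
Why: Heterogeneous allylic oxidation with MnO2 stops at the aldehyde and is neutral, so the geometry of the strained C4′=C5′ bond should be preserved.

Step 14
Reactants: 22 (1R,4Z,9S)-11,11-dimethyl-8-methylidenebicyclo[7.2.0]undec-4-ene-4-carbaldehyde; 23 trans-communic acid (labda-8(17),12E,14-trien-19-oic acid; 4S,5R,9S,10R)
Product: 24 C12′-aldehyde analogue of the target (cyclohexene ring C5′–C15–C14=C13(Me)–C12–C4′; CHO on C4′ cis to the C11 methylene on C12; C3′ and C6′ trans)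
Conditions: 23 (3 equiv), BHT (cat.), toluene (1 M), 90 °C, sealed tube, dark
Reagents that add atoms: none
Why: Thermal normal-demand Diels–Alder reaction of the strain-activated trans-cyclononene enal, in which the unsubstituted diene terminus C15 bonds to the β-carbon C5′ and C12 to C4′, the formyl group lies endo (placing C11 cis to C12′), and the diene adds to the outer olefin face, the same face that this ring system exposes in forming the natural (4R,5R)-epoxide, so that C4′, C5′ and C12 are set together while the trans olefin geometry is transferred suprafacially into the trans disposition of C3′ and C6′.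

Step 15
Reactants: 24 C12′-aldehyde analogue of the target
Product: 25 target CNP0330729.1 (C12′,C19-diacid)
Conditions: NaClO2, NaH2PO4, 2-methyl-2-butene (excess), t-BuOH/THF/H2O, 0 → 23 °C
Reagents that add atoms: sodium chlorite, [Na+].[O-]Cl=O
Why: Pinnick oxidation converts the neopentyl aldehyde into the carboxylic acid without an enolisable position to epimerise, while the alkene scavenger removes hypochlorous acid before it can attack the three olefins.

**Compound list**

1 | cyclohex-2-en-1-one | O=C1C=CCCC1 | starting material
2 | isobutene | C=C(C)C | starting material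
3 | (1S,6R)-7,7-dimethylbicyclo[4.2.0]octan-2-one (trans-fused photoadduct) | O=C1CCC[C@@H]2[C@@H]1CC2(C)C | intermediate
4 | (1R,6R)-7,7-dimethylbicyclo[4.2.0]octan-2-one (cis-fused) | O=C1CCC[C@@H]2[C@H]1CC2(C)C | intermediate
5 | dimethyl carbonate | COC(=O)OC | starting material
6 | methyl (1R,6R)-7,7-dimethyl-2-oxobicyclo[4.2.0]octane-3-carboxylate (C3 left open: epimers and enol interconvert) | O=C1C(C(=O)OC)CC[C@@H]2[C@H]1CC2(C)C | intermediate
7 | methyl (1R,3R,6R)-3-(hydroxymethyl)-7,7-dimethyl-2-oxobicyclo[4.2.0]octane-3-carboxylate | O=C1[C@@](CO)(C(=O)OC)CC[C@@H]2[C@H]1CC2(C)C | intermediate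
8 | methyl (1R,3R,6R)-3-(tert-butyldiphenylsilyloxymethyl)-7,7-dimethyl-2-oxobicyclo[4.2.0]octane-3-carboxylate | O=C1[C@@](CO[Si](c3ccccc3)(c3ccccc3)C(C)(C)C)(C(=O)OC)CC[C@@H]2[C@H]1CC2(C)C | intermediate
9 | methyl propiolate | C#CC(=O)OC | starting material
10 | methyl (1R,2S,3R,6R)-3-(tert-butyldiphenylsilyloxymethyl)-2-hydroxy-2-(3-methoxy-3-oxoprop-1-ynyl)-7,7-dimethylbicyclo[4.2.0]octane-3-carboxylate | O[C@@]1(C#CC(=O)OC)[C@@](CO[Si](c3ccccc3)(c3ccccc3)C(C)(C)C)(C(=O)OC)CC[C@@H]2[C@H]1CC2(C)C | intermediate
11 | methyl (1R,2R,3R,6R)-3-(tert-butyldiphenylsilyloxymethyl)-2-hydroxy-2-(3-methoxy-3-oxopropyl)-7,7-dimethylbicyclo[4.2.0]octane-3-carboxylate | O[C@@]1(CCC(=O)OC)[C@@](CO[Si](c3ccccc3)(c3ccccc3)C(C)(C)C)(C(=O)OC)CC[C@@H]2[C@H]1CC2(C)C | intermediate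
12 | spiro-γ-lactone at C8′ (lactone O syn, CH2CH2 arm anti to the cyclobutane; C4′ bears CO2Me syn and CH2OTBDPS anti) | O=C1CC[C@]2(O1)[C@@](CO[Si](c4ccccc4)(c4ccccc4)C(C)(C)C)(C(=O)OC)CC[C@@H]3[C@H]2CC3(C)C | intermediate
13 | trans-fused tricyclic hydroxy β-keto ester (CO2Me on C6′ of ketol 15; C6′ enolisable) | O=C1C(C(=O)OC)C[C@]2(O)[C@]1(CO[Si](c4ccccc4)(c4ccccc4)C(C)(C)C)CC[C@@H]3[C@H]2CC3(C)C | intermediate
14 | trans-fused tricyclic hydroxy β-keto acid (CO2H on C6′ of ketol 15) | O=C1C(C(=O)O)C[C@]2(O)[C@]1(CO[Si](c4ccccc4)(c4ccccc4)C(C)(C)C)CC[C@@H]3[C@H]2CC3(C)C | intermediate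
15 | trans-fused 4/6/5 tricyclic ketol (C5′ ketone; C8′–OH syn to cyclobutane; C4′–CH2OTBDPS anti) | O=C1CC[C@]2(O)[C@]1(CO[Si](c4ccccc4)(c4ccccc4)C(C)(C)C)CC[C@@H]3[C@H]2CC3(C)C | intermediate
16 | trans-fused tricyclic diol (C5′–OH cis to the C12′ arm, trans to C8′–OH) | O[C@H]1CC[C@]2(O)[C@]1(CO[Si](c4ccccc4)(c4ccccc4)C(C)(C)C)CC[C@@H]3[C@H]2CC3(C)C | intermediate
17 | C5′ methanesulfonate of 16 | CS(=O)(=O)O[C@H]1CC[C@]2(O)[C@]1(CO[Si](c4ccccc4)(c4ccccc4)C(C)(C)C)CC[C@@H]3[C@H]2CC3(C)C | intermediate
18 | (1R,4Z,9R)-4-(tert-butyldiphenylsilyloxymethyl)-11,11-dimethylbicyclo[7.2.0]undec-4-en-8-one (ring-trans olefin, cis 4/9 fusion) | O=C1CC/C=C(CO[Si](c3ccccc3)(c3ccccc3)C(C)(C)C)/CC[C@@H]2[C@H]1CC2(C)C | intermediate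
19 | (1R,4Z,9S)-4-(tert-butyldiphenylsilyloxymethyl)-11,11-dimethylbicyclo[7.2.0]undec-4-en-8-one (ring-trans olefin, trans 4/9 fusion) | O=C1CC/C=C(CO[Si](c3ccccc3)(c3ccccc3)C(C)(C)C)/CC[C@@H]2[C@@H]1CC2(C)C | intermediate
20 | (1R,4Z,9S)-4-(tert-butyldiphenylsilyloxymethyl)-11,11-dimethyl-8-methylidenebicyclo[7.2.0]undec-4-ene | C=C1CC/C=C(CO[Si](c3ccccc3)(c3ccccc3)C(C)(C)C)/CC[C@@H]2[C@@H]1CC2(C)C | intermediate
21 | [(1R,4Z,9S)-11,11-dimethyl-8-methylidenebicyclo[7.2.0]undec-4-en-4-yl]methanol | C=C1CC/C=C(CO)/CC[C@@H]2[C@@H]1CC2(C)C | intermediate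
22 | (1R,4Z,9S)-11,11-dimethyl-8-methylidenebicyclo[7.2.0]undec-4-ene-4-carbaldehyde | C=C1CC/C=C(C=O)/CC[C@@H]2[C@@H]1CC2(C)C | intermediate
23 | trans-communic acid, (1S,4aR,5S,8aR)-1,4a-dimethyl-6-methylidene-5-[(2E)-3-methylpenta-2,4-dienyl]decahydronaphthalene-1-carboxylic acid | C=C/C(C)=C/C[C@H]1C(=C)CC[C@@H]2[C@]1(C)CCC[C@]2(C)C(=O)O | starting material
24 | Diels–Alder adduct, C12′-aldehyde analogue of the target | C=C1CC[C@H]2CC=C(C)[C@@H](C[C@H]3C(=C)CC[C@@H]4[C@]3(C)CCC[C@]4(C)C(=O)O)[C@]2(C=O)CC[C@@H]2[C@@H]1CC2(C)C | intermediate
25 | CNP0330729.1 | C=C1CC[C@H]2CC=C(C)[C@@H](C[C@H]3C(=C)CC[C@@H]4[C@]3(C)CCC[C@]4(C)C(=O)O)[C@]2(C(=O)O)CC[C@@H]2[C@@H]1CC2(C)C | target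

**Step count and risks**

Total steps: 15. Longest linear sequence: 15 (1 → 25); 23 enters at step 14 without prior steps.

Most likely to fail, in this order:

Step 14. The cycloaddition joins a trisubstituted dienophile to a substituted diene terminus, so it may be slow enough for the diene to oligomerise first, and face, endo/exo or regiochemical selection may be incomplete. The fallback inverts oxidation and cycloaddition. Enal 22 is oxidised with NaClO2/NaH2PO4/2-methyl-2-butene to (1R,4Z,9S)-11,11-dimethyl-8-methylidenebicyclo[7.2.0]undec-4-ene-4-carboxylic acid F1, and F1 is combined with 23 as a concentrated acid–acid pair (neat melt or aqueous suspension, 60–80 °C). Carboxylic acid pairing and hydrophobic packing then take the place of formyl activation, and the cycloaddition should give 25 directly, rejoining the route at its final compound.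

Step 7. Closure of a trans-fused cyclopentanone through a bridged keto lactone may be slow, and the alkoxide released next to the new ketone may open the ring by retro-aldol cleavage and scramble the ring fusion. The fallback avoids both the lactone and any free alkoxide. Alkynoate 10 is hydrogenated (H2, Pd/C, EtOAc) and 11 is isolated without acid, then silylated at the tertiary hydroxyl (TMSOTf, 2,6-lutidine, CH2Cl2, −78 °C) to the trimethylsilyl ether of the hydroxy diester F2. An ordinary diester Dieckmann condensation (NaN(SiMe3)2, THF) gives the C8′-O-trimethylsilyl β-keto ester F3. Aqueous NaOH followed by HCl removes the trimethylsilyl group and the ester and decarboxylates through 13 and 14, returning to the route at ketol 15.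

Step 5. The carbonyl is flanked by a quaternary and a tertiary carbon, so addition may stall and leave time for enolisation toward C9′ or attack of the acetylide on the ester. The fallback replaces the polar addition by a radical one. Ketone 8 is treated with SmI2, methyl acrylate (C=CC(=O)OC) and t-BuOH in THF at 0 °C. The ketyl radical adds to the acrylate from the face opposite the cyclobutane, and the resulting trivalent samarium alkoxide lactonises, which should give spirolactone 12 directly and rejoin the route there; no compound outside the list arises (F0).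

**Further compounds**

F1 | step 14 | (1R,4Z,9S)-11,11-dimethyl-8-methylidenebicyclo[7.2.0]undec-4-ene-4-carboxylic acid | C=C1CC/C=C(C(=O)O)/CC[C@@H]2[C@@H]1CC2(C)C
F2 | step 7 | trimethylsilyl ether (at C8′–O) of hydroxy diester 11 | C[Si](C)(C)O[C@@]1(CCC(=O)OC)[C@@](CO[Si](c3ccccc3)(c3ccccc3)C(C)(C)C)(C(=O)OC)CC[C@@H]2[C@H]1CC2(C)C
F3 | step 7 | C8′-O-trimethylsilyl derivative of hydroxy β-keto ester 13 | O=C1C(C(=O)OC)C[C@]2(O[Si](C)(C)C)[C@]1(CO[Si](c4ccccc4)(c4ccccc4)C(C)(C)C)CC[C@@H]3[C@H]2CC3(C)C
F0 | step 5 | none | none
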